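**Plan**
Ring atoms: O1, C2 (bears the CBr2Et chain), C3, C4 (C=O), C5, C6. The retrosynthesis first cuts the two side-chain C–Br bonds and the C3–Br bond, then opens the ring at C3–C4 and O1–C6.
Enabling feature: the segment C4(=O)–C5(Br)=C6(Br)–O1 has the skeleton and halogen pattern of a 2,3,3-tribromoacryloyl group whose terminal carbon has traded one bromine for the ring oxygen. The rest (O1–C2–C3 plus the three-carbon chain) is pentan-2-one as its methyl-side enolate.
Forward: propiolic acid is brominated at its C–H, then across the triple bond, and activated as the acid chloride (three steps).
The acid chloride acylates the kinetic enolate of pentan-2-one (C3–C4). The diketonate oxygen then displaces one bromide of the CBr2 end (O1–C6), so the only ring, the 4H-pyran-4-one, forms in that flask with C5–Br and C6–Br already in place.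
Electrophilic bromination at C3 and radical gem-dibromination of the CH2 next to C2 complete the target.
Stereochemistry: the target has no stereocentre and no stereogenic double bond, so nothing has to be set.

Key step: step 4

Remark: atom labels O1–C6 in the text always follow the numbering defined above, even where the systematic name of an intermediate numbers the ring the other way round. C6–Br in all bromopyranones of the route is a vinylogous acyl bromide, so alcohols, amines and aqueous base are kept out of their reactions and work-ups.

Step 1
Reactants: 1 propiolic acid
Product: 2 3-bromopropiolic acid
Conditions: Br2 (1.05 equiv), KOH (aq), 0 °C; then cold dilute H2SO4, Et2O extraction, no heating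
Reagents that add atoms: bromine, BrBr
Why: Hypobromite bromination of a terminal alkyne, in which the acidic acetylenic C–H of the propiolate is exchanged for Br+ from KOBr made in the flask, is a long-established preparation of this acid, and the low temperature holds back decarboxylation of the bromopropiolate salt.

Step 2
Reactants: 2 3-bromopropiolic acid
Product: 3 2,3,3-tribromoacrylic acid
Conditions: Br2 (1.1 equiv), CHCl3, 0 → 23 °C, ambient light
Reagents that add atoms: bromine, BrBr
Why: Addition of Br2 across the triple bond of a haloalkynoic acid stops at the alkene because the tribromoalkene is too electron-poor and crowded to take up more bromine, and no E/Z isomers can arise since the terminal carbon ends up with two identical bromines.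

Step 3
Reactants: 3 2,3,3-tribromoacrylic acid
Product: 4 2,3,3-tribromoacryloyl chloride
Conditions: (COCl)2 (1.3 equiv), DMF (cat.), CH2Cl2, 0 → 23 °C; concentrate, use directly
Reagents that add atoms: oxalyl chloride, O=C(Cl)C(=O)Cl
Why: Vilsmeier-catalysed acid chloride formation is routine for α,β-unsaturated acids; this acid has no α-hydrogen, so no ketene can form, the by-products are gases, and the mild temperature with only catalytic chloride salt keeps Br/Cl exchange on the alkene from starting.

Step 4
Reactants: 4 2,3,3-tribromoacryloyl chloride; 5 pentan-2-one
Product: 8 2,3-dibromo-6-propyl-4H-pyran-4-one, via lithium pent-1-en-2-olate 6 (not isolated), via lithium diketonate 7 (not isolated)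
Conditions: LiN(SiMe3)2 (2.1 equiv), 5 (2.1 equiv, added to the base), toluene–THF, −78 °C; 4 (1.0 equiv), −78 °C; LiBr (5 equiv, THF soln), DMPU, −78 → 23 °C; pH 7 buffer
Reagents that add atoms: none
Why: Proposed new method: LiN(SiMe3)2 takes a methyl proton of 5 under kinetic control to give 6, the carbon of 6 attacks the acyl carbon of 4 with loss of chloride (bond C3–C4), and the second equivalent of 6 at once deprotonates the new 1,3-diketone to 7, so that neither amide base nor simple enolate is left when the flask is warmed. On warming, 7 has to open its U-shaped lithium chelate and turn about the C3–C4 bond into the sickle form, which DMPU eases, and the oxygen on the propyl-bearing carbon then adds to the CBr2 terminus and bromide is expelled from the α-bromo enolate so formed (bond O1–C6), a vinylic addition–elimination that closes the single ring in the 6-endo-trig mode and is pulled forward by the cross-conjugated, partly aromatic pyranone. The closest known reaction types are the C-acylation of lithium ketone enolates by acid chlorides to 1,3-diketones and the closure of γ-pyrones and chromones from β-halovinyl or β,β-dihalovinyl ketones by an internal oxygen nucleophile, whereas their combination in one flask on a perbrominated acryloyl unit has not been shown. No stereocentre is formed, and because both groups on the terminal carbon are bromine a leaving group is within reach of the oxygen whichever way the alkene is oriented, so no alkene geometry has to be controlled. The step needs methyl-side enolisation (hindered base, −78 °C, ketone added to base), attack of the enolate carbon at C=O instead of O-acylation or attack at CBr2 (tight lithium ion pair in a toluene-rich medium, the acyl chloride being much the fastest electrophile, the crowded and twisted tribromovinyl group a poor one at −78 °C, and any enol ester formed being itself an acyl donor towards 6), and closure through oxygen, which is secured because closure through the central carbon would need a four-membered ring. The added LiBr keeps bromide in large excess over the LiCl released, so that halide exchange at C6, a vinylogous acyl bromide position, stays degenerate.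

Step 5
Reactants: 8 2,3-dibromo-6-propyl-4H-pyran-4-one
Product: 9 2,3,5-tribromo-6-propyl-4H-pyran-4-one
Conditions: Br2 (1.5 equiv), ClCH2CH2Cl, 60 °C, dark, N2 sweep
Reagents that add atoms: bromine, BrBr
Why: Electrophilic bromination of a 4-pyranone at its only free ring position, C3, is a known reaction type; C3 is the β-carbon of the O1–C2=C3 enol ether and is activated by the alkyl group on C2, the non-nucleophilic solvent spares C6–Br, and any stray bromination of the side-chain methylene only anticipates step 6.

Step 6
Reactants: 9 2,3,5-tribromo-6-propyl-4H-pyran-4-one
Product: 11 2,3,5-tribromo-6-(1,1-dibromopropyl)-4H-pyran-4-one, via 1-bromopropyl pyranone 10 (not isolated)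
Conditions: NBS (2.5 equiv), AIBN (cat.), PhCF3, 80 °C
Reagents that add atoms: N-bromosuccinimide, O=C1CCC(=O)N1Br
Why: In this Wohl–Ziegler bromination the bromine atom abstracts hydrogen only from the methylene next to C2, where the radical is delocalised allylically into the ring; the first bromine stabilises the second radical at the same carbon, and the electron-poor ring disfavours ionisation and HBr loss from the bromides formed.

**Compound list**
1 | propiolic acid (prop-2-ynoic acid) | C#CC(=O)O | starting material
2 | 3-bromopropiolic acid | O=C(O)C#CBr | intermediate
3 | 2,3,3-tribromoacrylic acid | O=C(O)C(Br)=C(Br)Br | intermediate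
4 | 2,3,3-tribromoacryloyl chloride | O=C(Cl)C(Br)=C(Br)Br | intermediate
5 | pentan-2-one | CCCC(C)=O | starting material
6 | lithium pent-1-en-2-olate | C=C([O-])CCC.[Li+] | intermediate
7 | lithium (4Z)-1,1,2-tribromo-3-oxoocta-1,4-dien-5-olate | CCC/C([O-])=C/C(=O)C(Br)=C(Br)Br.[Li+] | intermediate
8 | 2,3-dibromo-6-propyl-4H-pyran-4-one | CCCc1cc(=O)c(Br)c(Br)o1 | intermediate
9 | 2,3,5-tribromo-6-propyl-4H-pyran-4-one | CCCc1oc(Br)c(Br)c(=O)c1Br | intermediate
10 | (±)-2,3,5-tribromo-6-(1-bromopropyl)-4H-pyran-4-one | CCC(Br)c1oc(Br)c(Br)c(=O)c1Br | intermediate
11 | 2,3,5-tribromo-6-(1,1-dibromopropyl)-4H-pyran-4-one | CCC(Br)(Br)c1oc(Br)c(Br)c(=O)c1Br | target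

Total step count: 6. Longest linear sequence: 6 (1 → 2 → 3 → 4 → 8 → 9 → 11); 5 enters at step 4 as bought.

**Steps most likely to fail**

Step 4. Several processes could defeat this step:
- O-acylation or double acylation of the enolate.
- Erosion of the methyl-side regiochemistry by proton exchange with the ketone returned by the internal proton transfer.
- Halophilic or conjugate attack of the enolate on the tribromovinyl group.
- A diketonate that stays locked in its chelate and does not close.
- Attack of unclosed diketonate at C6 of freshly formed ring.

The fallback uses known chemistry in three separate operations. It sets out from 5 and 4 and returns to the route at 8. Compound 5 is converted with LiN(iPr)2 and Me3SiCl (THF, −78 °C), by way of 6, into the kinetic silyl enol ether 2-(trimethylsilyloxy)pent-1-ene F1, whose regiochemical purity can be secured by distillation. F1 is acylated by 4 under ZnCl2 in CH2Cl2. This is the Lewis-acid acylation of a silyl enol ether by an acid chloride, with no basic enolate or amide present, and it should give the neutral diketone 1,1,2-tribromooct-1-ene-3,5-dione F2, which is isolated. F2 is then closed with anhydrous K2CO3 in acetone at 23 °C, the base-induced vinylic substitution long used to make γ-pyrones from β-halovinyl diketones, to give 8.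

Step 6. The reaction may stall after the first bromination, because the second hydrogen abstraction occurs at a crowded, electron-poor carbon flanked by C3–Br. Thermal loss of HBr from the side-chain bromides, followed by re-addition of bromine, could also scramble the halogens along the chain. The fallback replaces the radical chain by an ionic sequence at low temperature. It sets out from 9 and returns at 11. Compound 9 is deprotonated at the side-chain methylene with LiN(SiMe3)2 (THF, −78 °C), the standard γ-deprotonation of 2-alkyl-4-pyranones. The extended enolate is quenched with BrCCl2CCl2Br to give 10, which is now isolated. The same two operations on 10, whose remaining C–H is more acidic, should give 11.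

Step 5. Electrophilic substitution may be sluggish on a ring already carrying two bromines, protonation of the pyranone by the HBr released would deactivate it further, and forcing conditions could cause solvolytic loss of the C6 bromine. The fallback places this bromine at the open-chain stage, where the carbon is the highly nucleophilic centre of a 1,3-diketonate. It sets out from 4 and 5 and returns at 9. Diketonate 7 is generated as in step 4 and treated at −78 °C with NBS (1.0 equiv) before any warming, giving (±)-1,1,2,4-tetrabromooct-1-ene-3,5-dione F3. The succinimide anion released deprotonates F3 again, and after addition of LiBr and DMPU and warming, the same O1–C6 closure should deliver 9 directly.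

**Further compounds**
F1 | step 4 | 2-(trimethylsilyloxy)pent-1-ene | C=C(CCC)O[Si](C)(C)C
F2 | step 4 | 1,1,2-tribromooct-1-ene-3,5-dione | CCCC(=O)CC(=O)C(Br)=C(Br)Br
F0 | step 6 | none | none
F3 | step 5 | (±)-1,1,2,4-tetrabromooct-1-ene-3,5-dione | CCCC(=O)C(Br)C(=O)C(Br)=C(Br)Br
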